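## Retrosynthetic overview

1. The C12–C14 and C3–C11 bonds are cut together as one radical cascade with loss of HCl. This leads back to a 3-chloro-3-prenylbicyclo[3.3.1]nonane-2,4,9-trione that carries an endo prenyl group on C7.
2. The C1–C8 bond is cut as attack of the enolised benzoyl triketone on a tertiary C8 cation. This leads back to a monocyclic, dearomatised benzoylphloroglucinol with geranyl and lavandulyl on C5, and Cl and prenyl on C3.
3. One chlorine atom does three jobs. It sends the dearomatising alkylation to the geranyl-bearing carbon, it blocks the more nucleophilic C3 so the cation must close on C1, and it is the radical trigger at the end.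
4. The monocycle comes from 2,4,6-trihydroxybenzophenone, NCS, geranyl bromide, prenyl bromide and (S)-lavandulol. The lavandulol is made by auxiliary-controlled deconjugative prenylation of a senecioyl imide and is the only source of chirality.
5. Ring order: first the C1–C8–C7–C6–C5–C9 ring (bicyclo[3.3.1]), then the seven-membered homoadamantane ring (C3–C11), then the cyclopentane (C12–C14).

Assumption: acylphloroglucinol numbering is kept for all precursors (C1 benzoyl-bearing carbon, C2, C3, C4, C5 geranyl-bearing carbon, C6, C7, C8 = CMe2, C9 = bridging C=O; C10–C12 = CH2–CH=CMe2 on C7; C13–C15 = CH2–CH=CMe2 on C3), and each enolised di- or triketone is drawn as one tautomer.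

## Route

Step 1
Reactants: 1 2,4,6-trihydroxybenzophenone
Product: 2 3-chloro-2,4,6-trihydroxybenzophenone
Conditions: NCS (1.0 equiv), MeCN, 0 °C
Reagents that add atoms: N-chlorosuccinimide, O=C1CCC(=O)N1Cl
Why: Electrophilic aromatic chlorination of the phloroglucinol ring stops after one chlorine because that chlorine lowers the ring's nucleophilicity, and no stereocentre is formed.

Step 2
Reactants: 2 3-chloro-2,4,6-trihydroxybenzophenone; 3 geranyl bromide [(E)-1-bromo-3,7-dimethylocta-2,6-diene]
Product: 4 3-chloro-5-[(E)-geranyl]-2,4,6-trihydroxybenzophenone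
Conditions: KOH (2 equiv), H2O–MeOH, 0 °C to rt
Reagents that add atoms: none
Why: C-alkylation of a phloroglucinolate with an allylic bromide in protic medium (hydrogen-bonded oxygens push the reaction to carbon) occurs at the only free ring C–H, which rearomatises, and the E alkene of 3 is untouched.

Step 3
Reactants: 5 (S)-4-benzyloxazolidin-2-one; 6 3-methylbut-2-enoyl chloride
Product: 7 (S)-4-benzyl-3-(3-methylbut-2-enoyl)oxazolidin-2-one
Conditions: n-BuLi, THF, −78 °C; then 6, −78 to 0 °C
Reagents that add atoms: none
Why: N-acylation of the lithiated oxazolidinone with an acid chloride is the standard way to load the auxiliary and leaves its stereocentre untouched.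

Step 4
Reactants: 7 (S)-4-benzyl-3-(3-methylbut-2-enoyl)oxazolidin-2-one; 8 prenyl bromide (1-bromo-3-methylbut-2-ene)
Product: 9 (S)-4-benzyl-3-[(S)-5-methyl-2-(prop-1-en-2-yl)hex-4-enoyl]oxazolidin-2-one
Conditions: NaN(SiMe3)2, THF, −78 °C; then 8, −78 to −40 °C
Reagents that add atoms: none
Why: In this Evans-type asymmetric deconjugative α-alkylation, γ-deprotonation gives the sodium-chelated Z-dienolate, prenyl bromide attacks its α-carbon opposite the benzyl group, and this sets the future C7 (S in 9, dr expected above 95:5) while the double bond moves out of conjugation to become the isopropenyl group.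

Step 5
Reactants: 9 (S)-4-benzyl-3-[(S)-5-methyl-2-(prop-1-en-2-yl)hex-4-enoyl]oxazolidin-2-one
Product: 10 (S)-lavandulol [(S)-5-methyl-2-(prop-1-en-2-yl)hex-4-en-1-ol]
Conditions: LiBH4, H2O (1 equiv), Et2O, 0 °C
Reagents that add atoms: none
Why: Reductive removal of the auxiliary (imide to primary alcohol) with LiBH4 is mild enough not to epimerise or reconjugate the α-vinyl centre, and it spares both alkenes.

Step 6
Reactants: 10 (S)-lavandulol; 4 3-chloro-5-[(E)-geranyl]-2,4,6-trihydroxybenzophenone; 8 prenyl bromide
Product: 13 (4S)-2-benzoyl-6-chloro-4-[(E)-geranyl]-3-hydroxy-4-[(2R)-5-methyl-2-(prop-1-en-2-yl)hex-4-en-1-yl]-6-prenylcyclohex-2-ene-1,5-dione (route numbering 5S 7R; both C3 epimers), via lavandulyl triflate 11 (not isolated), via chlorodienone 12 (not isolated)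
Conditions: 10, Tf2O, 2,6-lutidine, CH2Cl2, −78 °C; cannulated into 4, LiN(SiMe3)2 (4.3 equiv), THF, −78 to 0 °C; then 8, 0 °C to rt; aq. HCl
Reagents that add atoms: triflic anhydride, O=S(=O)(OS(=O)(=O)C(F)(F)F)C(F)(F)F (its triflyl group is found in 11 only)
Why: This is an alkylative dearomatisation followed by enolate C-allylation, in which the lithium trianion of 4 displaces the primary triflate (SN2, C7 untouched) through its only alkyl-bearing ring carbon because chlorine deactivates the other one; the dianion of 12 then takes the allylic bromide at its most electron-rich carbon C3; C5 forms without facial bias (about 1:1, the 5-epimer is carried along and removed after step 7); and the C3 configuration does not matter because C3 becomes a planar radical in step 8.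

Step 7
Reactants: 13 (4S)-2-benzoyl-6-chloro-4-[(E)-geranyl]-3-hydroxy-4-[(2R)-5-methyl-2-(prop-1-en-2-yl)hex-4-en-1-yl]-6-prenylcyclohex-2-ene-1,5-dione
Product: 14 (1S,5S,7R)-1-benzoyl-3-chloro-5-[(E)-geranyl]-8,8-dimethyl-3,7-diprenylbicyclo[3.3.1]nonane-2,4,9-trione (C7 prenyl endo; both C3 epimers)
Conditions: Co(C36H52N2O2) [cobalt complex of N,N'-bis(3,5-di-tert-butylsalicylidene)-1,2-cyclohexanediamine] (5 mol %), 1-fluoro-2,4,6-trimethylpyridinium triflate (1.5 equiv), PhSiH3 (1.5 equiv), HFIP–CH2Cl2 1:1, 0 °C; SiO2 separation from the 7-exo isomer that arises from the 5-epimer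
Reagents that add atoms: none
Why: Proposed new method: the bulky cobalt hydride formed from the divalent cobalt complex, the N–F oxidant and the silane transfers a hydrogen atom only to the 1,1-disubstituted isopropenyl group (the four trisubstituted alkenes are too hindered), and the tertiary radical is oxidised through an alkylcobalt to the same C8 cation that prenyl transfer creates in the biosynthesis; since C3 is quaternary the only carbon nucleophile left is C1 of the enolised triketone, whose oxygens are masked by hydrogen bonding to HFIP; the three-atom tether delivers C8 to the face of C1 syn to C6, so C1 (S) follows from C5, and a boat-like transition state over the C9 carbonyl keeps C10 outward and leaves the C7 prenyl endo; the closest known reaction types are hydrogen-atom-transfer-initiated radical–polar crossover hydrofunctionalisations and polyene cyclisations of 1,1-disubstituted alkenes, and acid-mediated cationic closures of lavandulyl-type acylphloroglucinols.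

Step 8
Reactants: 14 (1S,5S,7R)-1-benzoyl-3-chloro-5-[(E)-geranyl]-8,8-dimethyl-3,7-diprenylbicyclo[3.3.1]nonane-2,4,9-trione
Product: 16 CNP0110731.1 (1S 3S 5R 7R 11S 14S; the trione core of 14 with new C3–C11 and C12–C14 bonds and an isopropenyl group on C14), via cage chloride 15 (not isolated)
Conditions: CuCl (0.3 equiv), 2,2'-bipyridine (0.3 equiv), MeCN, 80 °C; then DBU (3 equiv), 60 °C
Reagents that add atoms: none
Why: In this copper-catalysed chlorine atom-transfer radical cyclisation (Kharasch type) followed by E2 dehydrochlorination, monovalent copper abstracts the doubly carbonyl-activated C3 chlorine and the planar C3 radical can be reached only on its endo face by C11 of the endo prenyl group (transannular 7-exo-trig; C3 is fixed as S by the cage and C11 as S because C12 swings to the open C4/C6 side, away from the C8 methyls and the benzoyl group); the tertiary C12 radical then closes 5-exo-trig on C14 through a chair-like transition state that places C15 trans to C10 on the convex face (sets C14), chlorine returns from CuCl2(bipy) to C15, and DBU removes an unhindered methyl proton to give the isopropenyl group.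

## Compound list

1 | 2,4,6-trihydroxybenzophenone | O=C(c1ccccc1)c1c(O)cc(O)cc1O | starting material
2 | 3-chloro-2,4,6-trihydroxybenzophenone | O=C(c1ccccc1)c1c(O)cc(O)c(Cl)c1O | intermediate
3 | geranyl bromide | CC(C)=CCC/C(C)=C/CBr | starting material
4 | 3-chloro-5-[(E)-geranyl]-2,4,6-trihydroxybenzophenone | O=C(c1ccccc1)c1c(O)c(Cl)c(O)c(C/C=C(\C)CCC=C(C)C)c1O | intermediate
5 | (S)-4-benzyloxazolidin-2-one | O=C1N[C@@H](Cc2ccccc2)CO1 | starting material
6 | 3-methylbut-2-enoyl chloride | CC(C)=CC(=O)Cl | starting material
7 | (S)-4-benzyl-3-(3-methylbut-2-enoyl)oxazolidin-2-one | CC(C)=CC(=O)N1[C@@H](Cc2ccccc2)COC1=O | intermediate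
8 | prenyl bromide | CC(C)=CCBr | starting material
9 | (S)-4-benzyl-3-[(S)-5-methyl-2-(prop-1-en-2-yl)hex-4-enoyl]oxazolidin-2-one | C=C(C)[C@H](CC=C(C)C)C(=O)N1[C@@H](Cc2ccccc2)COC1=O | intermediate
10 | (S)-lavandulol | C=C(C)[C@H](CC=C(C)C)CO | intermediate
11 | (S)-lavandulyl triflate | C=C(C)[C@H](CC=C(C)C)COS(=O)(=O)C(F)(F)F | intermediate
12 | (6R)-2-benzoyl-4-chloro-6-[(E)-geranyl]-3,5-dihydroxy-6-[(2R)-5-methyl-2-(prop-1-en-2-yl)hex-4-en-1-yl]cyclohexa-2,4-dien-1-one | O=C1C(C(=O)c2ccccc2)=C(O)C(Cl)=C(O)[C@@]1(C/C=C(\C)CCC=C(C)C)C[C@@H](CC=C(C)C)C(C)=C | intermediate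
13 | (4S)-2-benzoyl-6-chloro-4-[(E)-geranyl]-3-hydroxy-4-[(2R)-5-methyl-2-(prop-1-en-2-yl)hex-4-en-1-yl]-6-prenylcyclohex-2-ene-1,5-dione, both epimers at the chlorine-bearing carbon | OC1=C(C(=O)c2ccccc2)C(=O)C(Cl)(CC=C(C)C)C(=O)[C@@]1(C/C=C(\C)CCC=C(C)C)C[C@@H](CC=C(C)C)C(C)=C | intermediate
14 | (1S,5S,7R)-1-benzoyl-3-chloro-5-[(E)-geranyl]-8,8-dimethyl-3,7-diprenylbicyclo[3.3.1]nonane-2,4,9-trione, C7 prenyl endo, both C3 epimers | ClC1(CC=C(C)C)C(=O)[C@@]2(C/C=C(\C)CCC=C(C)C)C[C@@H](CC=C(C)C)C(C)(C)[C@](C(=O)c3ccccc3)(C2=O)C1=O | intermediate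
15 | cage chloride: 16 with a 2-chloropropan-2-yl group in place of the isopropenyl group on C14 (1S,3S,5R,7R,11S,14R) | CC(C)(Cl)[C@@H]1C[C@@]23C(=O)[C@@]4(C/C=C(\C)CCC=C(C)C)C[C@@H](C[C@H]2C1(C)C)C(C)(C)[C@](C(=O)c1ccccc1)(C4=O)C3=O | intermediate
16 | CNP0110731.1: (1S,3S,5R,7R,11S,14S)-1-benzoyl-5-[(E)-geranyl]-8,8,12,12-tetramethyl-14-isopropenyl cage with a tetracyclo[7.3.1.1(3,11).0(3,7)]tetradecanetrione core | C=C(C)[C@@H]1C[C@@]23C(=O)[C@@]4(C/C=C(\C)CCC=C(C)C)C[C@@H](C[C@H]2C1(C)C)C(C)(C)[C@](C(=O)c1ccccc1)(C4=O)C3=O | target

## Step count and risks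

Total step count: 8.
Longest linear sequence: 6 (steps 3, 4, 5, 6, 7, 8, starting from 5 and 6).

**Step 7 is the most likely to fail.** The enolate oxygen on C9 can capture the C8 cation faster than the crowded C1. The endo geometry also forces a boat-like closure, and the N–F oxidant or the cobalt complex may attack the enol or the C3–Cl bond. The fallback sets out from 13 and comes back at 14. Compound 13 is closed on oxygen on purpose, using the same cobalt hydride couple in acetone without HFIP, where the harder oxygen end wins. This gives the dihydropyran-fused tertiary enol ether F4. That vinylogous ester is then ionised with BF3·OEt2 in CH2Cl2 at −40 °C, where no proton source touches the other alkenes. The ion pair recloses reversibly on oxygen and irreversibly on C1 (a Lewis-acid O-to-C 1,3-shift), which gives 14.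

**Step 6 is the second risk.**
- The hindered, rearrangement-prone triflate must build a quaternary carbon.
- The chlorine-bearing C3 of 12 may be allylated on oxygen instead of carbon.
- The product can pass its electrophilic chlorine to other enolates.

The fallback sets out from 1 and comes back at 13.
- Compound 1 is C-geranylated with 3 (KOH, H2O–MeOH) to 3-geranyl-2,4,6-trihydroxybenzophenone F1.
- This is C-prenylated with 8 to 3-geranyl-5-prenyl-2,4,6-trihydroxybenzophenone F2.
- F2 is alkylated with 11 and LiN(SiMe3)2 to the chlorine-free dienone F3. This step is statistical in which alkyl-bearing carbon reacts, so half of the material is lost as a regioisomer that must be separated.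
- F3 is chlorinated with NCS (CH2Cl2, 0 °C) at its most nucleophilic carbon C3, which gives 13.

**Step 8 is the third risk.**
- Chlorine may return to C12 before the 5-exo closure.
- C12 may swing to the wrong side and give the C11 epimer.
- Monovalent copper may reduce the C3 radical to the enolate.
- The elimination may give some isopropylidene isomer.

The fallback sets out from 14 and comes back at 16. Compound 14 is dechlorinated with Zn in AcOH to the enolised 3-prenyl trione F5. F5 is then oxidised with Mn(OAc)3·2H2O (2.2 equiv) and Cu(OAc)2·H2O (1 equiv) in AcOH at rt. Trivalent manganese makes the same C3 radical from the enol. Divalent copper ends the same 7-exo/5-exo cascade by oxidative elimination, which gives the less substituted alkene of 16 directly.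

## Further compounds

F1 | step 6 | 3-geranyl-2,4,6-trihydroxybenzophenone | O=C(c1ccccc1)c1c(O)cc(O)c(C/C=C(\C)CCC=C(C)C)c1O
F2 | step 6 | 3-geranyl-5-prenyl-2,4,6-trihydroxybenzophenone | O=C(c1ccccc1)c1c(O)c(CC=C(C)C)c(O)c(C/C=C(\C)CCC=C(C)C)c1O
F3 | step 6 | chlorine-free dienone: 12 with prenyl in place of chlorine (6R, side chain 2R) | O=C1C(C(=O)c2ccccc2)=C(O)C(CC=C(C)C)=C(O)[C@@]1(C/C=C(\C)CCC=C(C)C)C[C@@H](CC=C(C)C)C(C)=C
F4 | step 7 | dihydropyran-fused tertiary enol ether: 13 with an O–C8 bond from the C9 enol oxygen (C5 and C7 as in 13) | CC1(C)OC2=C(C(=O)c3ccccc3)C(=O)C(Cl)(CC=C(C)C)C(=O)[C@@]2(C/C=C(\C)CCC=C(C)C)C[C@H]1CC=C(C)C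
F5 | step 8 | enolised 3-prenyl trione: 14 without chlorine, C2 enol (C1, C5 and C7 as in 14, C7 prenyl endo) | CC(C)=CCC=1C(=O)[C@@]2(C/C=C(\C)CCC=C(C)C)C[C@@H](CC=C(C)C)C(C)(C)[C@](C(=O)c3ccccc3)(C2=O)C=1O
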